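**Retrosynthetic overview**

1. Numbering used here: side chain C1(OAc)–C2–C3–C4(–C15H3); ring C5=C10–C9H2–C8(O)–C7–C6(OH); C14 is the CH2O on C10; lactone C11 (α-carbon, carrying =C13H2), C12 (C=O), ring oxygen on C8.
2. Last events: C14 methacrylate by selective acylation of the primary allylic alcohol; before that the cyclohexene is closed at C5=C10 by ring-closing metathesis (second ring).
3. First ring: the γ-lactone, closed by the C11–C7 bond. A phosphonoacetate carbanion tethered through O8 opens a C6–C7 epoxide at C7 (5-exo-tet) and then olefinates formaldehyde in the same flask (C13).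
4. Enabling feature: C7 carries C11 and has an oxygenated carbon on each side. C8–O anchors an ester that acidifies C11 and places it five atoms from C7; C6–OH is the oxygen of an epoxide spanning C6–C7. The trans C7/C8 fusion with C6–OH cis to C11 corresponds, in the open chain, to the erythro trans-epoxy alcohol that a Sharpless epoxidation delivers.
5. Stereocentres: C4 bought ((S)-citronellal); C8 set by catalytic asymmetric allylation of a C1–C8 dienal with a C9/C10/C14 allylstannane; C6 and C7 relayed from C8 by matched Sharpless epoxidation and transferred stereospecifically in the key step.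

Key step: step 11

Remark: compounds 1, 2, 8, 10, 16 and 22 are taken as commercial; steps 6 and 7 (stannane 13) form the only side branch.

**Step 1**
Reactants: 1 (S)-citronellal; 2 formaldehyde (37% aqueous)
Product: 3 (3S)-3,7-dimethyl-2-methylideneoct-6-enal
Conditions: aq. CH2O, pyrrolidine (10 mol%), EtCO2H (10 mol%), i-PrOH, 45 °C
Reagents that add atoms: formaldehyde (2), C=O
Why: amine-catalysed Mannich condensation/elimination (organocatalytic α-methylenation of an aldehyde) should turn the CH2 next to the formyl group into C5(=CH2), the mild conditions leaving the C4 stereocentre untouched.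

**Step 2**
Reactants: 3 (3S)-3,7-dimethyl-2-methylideneoct-6-enal
Product: 5 (3S)-3-methyl-2-methylidenehexane-1,6-diol, via dialdehyde 4 (not isolated)
Conditions: O3, CH2Cl2, −78 °C (Sudan Red 7B end point); Me2S; then NaBH4, CeCl3·7H2O, MeOH, −40 → 0 °C
Reagents that add atoms: ozone, O=[O+][O-]
Why: indicator-controlled chemoselective ozonolysis should cleave the electron-rich trisubstituted alkene much faster than the electron-poor enal alkene, and Luche-type borohydride reduction should then reduce both aldehydes in the 1,2 sense.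

**Step 3**
Reactants: 5 (3S)-3-methyl-2-methylidenehexane-1,6-diol
Product: 6 (3S)-6-hydroxy-3-methyl-2-methylidenehexanal
Conditions: activated MnO2, CH2Cl2, rt
Reagents that add atoms: none
Why: MnO2 oxidation is selective for the allylic alcohol and should leave the saturated primary alcohol untouched.

**Step 4**
Reactants: 6 (3S)-6-hydroxy-3-methyl-2-methylidenehexanal
Product: 7 (4S)-5-formyl-4-methylhex-5-en-1-yl acetate
Conditions: Ac2O, pyridine, DMAP (cat.), CH2Cl2, 0 °C
Reagents that add atoms: acetic anhydride, CC(=O)OC(C)=O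
Why: standard acylation of the primary alcohol installs the C1 acetate of the target, which should survive all later steps.

**Step 5**
Reactants: 7 (4S)-5-formyl-4-methylhex-5-en-1-yl acetate; 8 (triphenylphosphoranylidene)acetaldehyde
Product: 9 (4S,6E)-4-methyl-5-methylidene-8-oxooct-6-en-1-yl acetate
Conditions: toluene, 70 °C
Reagents that add atoms: (triphenylphosphoranylidene)acetaldehyde (8), O=CC=P(c1ccccc1)(c1ccccc1)c1ccccc1
Why: Wittig reaction of a stabilised ylide should give the (E)-C6=C7 dienal, the less electrophilic product resisting a second homologation.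

**Step 6**
Reactants: 10 2-methylidenepropane-1,3-diol
Product: 11 2-{[(tert-butyldimethylsilyl)oxy]methyl}prop-2-en-1-ol
Conditions: NaH (1.0 equiv), THF, 0 °C; TBSCl (1.0 equiv), 0 °C → rt
Reagents that add atoms: tert-butyldimethylsilyl chloride, CC(C)(C)[Si](C)(C)Cl
Why: monosilylation of a symmetrical diol through its sparingly soluble monosodium alkoxide should give the mono-ether selectively.

**Step 7**
Reactants: 11 2-{[(tert-butyldimethylsilyl)oxy]methyl}prop-2-en-1-ol
Product: 13 tert-butyldimethyl({2-[(tributylstannyl)methyl]prop-2-en-1-yl}oxy)silane, via allylic mesylate 12 (not isolated)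
Conditions: n-BuLi, THF, −78 °C; MsCl, −78 → −20 °C; then Bu3SnLi (from Bu3SnH and LiN(iPr)2, THF, 0 °C), −78 → 0 °C
Reagents that add atoms: tributylstannyllithium (made in the flask), [Li][Sn](CCCC)(CCCC)CCCC; methanesulfonyl chloride (atoms kept only in 12), CS(=O)(=O)Cl
Why: SN2 displacement of a primary allylic sulfonate by a stannyl anion is the usual entry to 2-substituted allylstannanes and should give the C9/C10/C14 reagent.

**Step 8**
Reactants: 9 (4S,6E)-4-methyl-5-methylidene-8-oxooct-6-en-1-yl acetate; 13 tert-butyldimethyl({2-[(tributylstannyl)methyl]prop-2-en-1-yl}oxy)silane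
Product: 14 (4S,6E,8R)-10-{[(tert-butyldimethylsilyl)oxy]methyl}-8-hydroxy-4-methyl-5-methylideneundeca-6,10-dien-1-yl acetate
Conditions: (R)-BINOL (20 mol%), Ti(OiPr)4 (10 mol%), 4 Å molecular sieves, CH2Cl2, −20 °C; aq. NaHCO3
Reagents that add atoms: allylstannane 13, C=C(C[Sn](CCCC)(CCCC)CCCC)CO[Si](C)(C)C(C)(C)C
Why: Keck asymmetric allylation should add the 2-substituted allyl group 1,2 to the dienal, the (R)-BINOL–titanium catalyst directing Re-face attack and so setting C8 as R by catalyst control.

**Step 9**
Reactants: 14 (4S,6E,8R)-10-{[(tert-butyldimethylsilyl)oxy]methyl}-8-hydroxy-4-methyl-5-methylideneundeca-6,10-dien-1-yl acetate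
Product: 15 (4S)-5-[(2R,3R)-3-{(1R)-1-hydroxy-3-[(tert-butyldimethylsilyloxy)methyl]but-3-en-1-yl}oxiran-2-yl]-4-methylhex-5-en-1-yl acetate
Conditions: t-BuOOH (anhydrous), Ti(OiPr)4 (20 mol%), D-(−)-diisopropyl tartrate (24 mol%), 4 Å molecular sieves, CH2Cl2, −20 °C
Reagents that add atoms: tert-butyl hydroperoxide, CC(C)(C)OO
Why: Sharpless asymmetric epoxidation with the D-(−)-tartrate catalyst is matched with the (8R)-carbinol and should epoxidise only the allylic C6=C7 bond to the erythro trans-epoxy alcohol, fixing C6 and C7 from C8 and upgrading diastereomeric purity because the minor (8S)-alcohol reacts slowly.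

**Step 10**
Reactants: 15 (epoxy alcohol of step 9); 16 2-(diethoxyphosphoryl)acetic acid
Product: 17 (1R)-1-{(2R,3R)-3-[(3S)-6-acetoxy-3-methylhex-1-en-2-yl]oxiran-2-yl}-3-{[(tert-butyldimethylsilyl)oxy]methyl}but-3-en-1-yl 2-(diethoxyphosphoryl)acetate
Conditions: DCC, DMAP (cat.), CH2Cl2, 0 °C → rt
Reagents that add atoms: 2-(diethoxyphosphoryl)acetic acid (16), OC(=O)CP(=O)(OCC)OCC
Why: Steglich esterification of the secondary alcohol should attach the C11/C12 unit to O8 under neutral conditions that spare the vinyl epoxide.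

**Step 11**
Reactants: 17 (phosphonoacetate of step 10); 2 formaldehyde (as paraformaldehyde)
Product: 19 (4S,6S)-6-[(2R,3R)-2-(2-{[(tert-butyldimethylsilyl)oxy]methyl}prop-2-en-1-yl)-4-methylidene-5-oxooxolan-3-yl]-6-hydroxy-4-methyl-5-methylidenehexyl acetate, via phosphono lactone 18 (not isolated)
Conditions: NaH (1.05 equiv), THF, 0 → 55 °C; then (CH2O)n, 0 °C → rt
Reagents that add atoms: formaldehyde (2, as paraformaldehyde), C=O
Why: Proposed new method: deprotonation of 17 gives a phosphonate-stabilised ester carbanion at C11 that attacks the epoxide carbon C7 in an intramolecular SN2 displacement; the C6 alkoxide so released is protonated at once by the far more acidic α-phosphono lactone C–H, and the resulting carbanion of 18 olefinates formaldehyde (Horner–Wadsworth–Emmons) to give the C13 methylene. The closest known reactions are the telescoped intramolecular Michael addition/Horner–Wadsworth–Emmons olefination of phosphonoacetate esters of γ-hydroxy enones, the intermolecular opening of epoxides by phosphonoacetate anions (first stage of the Wadsworth–Emmons cyclopropanation) and stabilised-carbanion epoxide cyclisations of the epoxynitrile type; none of them joins an ester-tethered phosphonoacetate to an epoxide. The γ-lactone closes in the 5-exo-tet mode, with C11, C7 and the departing oxygen collinear. C7 is set by inversion in the SN2 step and C6 keeps its C–O configuration, so the erythro trans-epoxy ester should translate stereospecifically into the trans C7/C8 substitution and the C6 hydroxyl cis to C11 on the later ring, while C8 is untouched. The step needs attack at C7 and not at the allylic C6 (6-endo, δ-lactone); the smaller ring, the better trajectory and the shielding of C6 by the fully substituted C5 alkene carbon should favour C7. It also needs the C6 oxygen neither to translactonise nor to take over phosphorus, which one equivalent of base should secure because the alkoxide never persists, and the soft carbanion should leave the side-chain acetate alone.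

**Step 12**
Reactants: 19 (hydroxy methylene lactone of step 11)
Product: 20 (4S)-4-[(3aR,4S,7aR)-6-{[(tert-butyldimethylsilyl)oxy]methyl}-4-hydroxy-3-methylidene-2-oxo-2,3,3a,4,7,7a-hexahydro-1-benzofuran-5-yl]pentyl acetate
Conditions: RuCl2(=CH-C6H4-2-OiPr)[1,3-bis(2-methylphenyl)imidazolidin-2-ylidene] (10 mol%; the bis(2-methylphenyl) analogue of the second-generation Hoveyda–Grubbs catalyst), 1,4-benzoquinone (20 mol%), toluene (0.005 M), 80 °C, argon sparge
Reagents that add atoms: none
Why: ring-closing metathesis of the 1,7-diene should load the catalyst on the less hindered C10 alkene and close onto the C5 alkene with loss of ethene to give the tetrasubstituted C5=C10 bond, the small N-aryl carbene ligand being the one suited to tetrasubstituted olefins and the electron-poor methylene lactone staying out of the reaction.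

**Step 13**
Reactants: 20 (silyl ether of step 12)
Product: 21 (4S)-4-[(3aR,4S,7aR)-4-hydroxy-6-(hydroxymethyl)-3-methylidene-2-oxo-2,3,3a,4,7,7a-hexahydro-1-benzofuran-5-yl]pentyl acetate
Conditions: HF·pyridine, pyridine, THF, 0 °C
Reagents that add atoms: none
Why: buffered fluoride desilylation should free the primary C14 alcohol without base that could add to the methylene lactone, cleave the acetate or move the lactone to O6.

**Step 14**
Reactants: 21 (diol of step 13); 22 methacrylic anhydride
Product: 23 [(3aR,4S,7aR)-5-[(2S)-5-acetoxypentan-2-yl]-4-hydroxy-3-methylidene-2-oxo-2,3,3a,4,7,7a-hexahydro-1-benzofuran-6-yl]methyl 2-methylprop-2-enoate (CNP0122587.1)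
Conditions: methacrylic anhydride (1.1 equiv), Et3N, DMAP (5 mol%), CH2Cl2, −20 °C
Reagents that add atoms: methacrylic anhydride (22), C=C(C)C(=O)OC(=O)C(C)=C
Why: DMAP-catalysed acylation should take the unhindered primary allylic C14–OH in preference to the C6–OH, which is secondary and flanked by the tetrasubstituted alkene and the ring fusion.

**Compound list**

1 | (S)-citronellal, (3S)-3,7-dimethyloct-6-enal | O=CC[C@@H](C)CCC=C(C)C | starting material
2 | formaldehyde (formalin in step 1, paraformaldehyde in step 11) | C=O | starting material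
3 | (3S)-3,7-dimethyl-2-methylideneoct-6-enal | C=C(C=O)[C@@H](C)CCC=C(C)C | intermediate
4 | (3S)-3-methyl-2-methylidenehexanedial (not isolated) | C=C(C=O)[C@@H](C)CCC=O | intermediate
5 | (3S)-3-methyl-2-methylidenehexane-1,6-diol | C=C(CO)[C@@H](C)CCCO | intermediate
6 | (3S)-6-hydroxy-3-methyl-2-methylidenehexanal | C=C(C=O)[C@@H](C)CCCO | intermediate
7 | (4S)-5-formyl-4-methylhex-5-en-1-yl acetate | C=C(C=O)[C@@H](C)CCCOC(C)=O | intermediate
8 | (triphenylphosphoranylidene)acetaldehyde | O=CC=P(c1ccccc1)(c1ccccc1)c1ccccc1 | starting material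
9 | (4S,6E)-4-methyl-5-methylidene-8-oxooct-6-en-1-yl acetate | O=C/C=C/C(=C)[C@@H](C)CCCOC(C)=O | intermediate
10 | 2-methylidenepropane-1,3-diol | C=C(CO)CO | starting material
11 | 2-{[(tert-butyldimethylsilyl)oxy]methyl}prop-2-en-1-ol | C=C(CO)CO[Si](C)(C)C(C)(C)C | intermediate
12 | 2-{[(tert-butyldimethylsilyl)oxy]methyl}prop-2-en-1-yl methanesulfonate (not isolated) | C=C(COS(C)(=O)=O)CO[Si](C)(C)C(C)(C)C | intermediate
13 | tert-butyldimethyl({2-[(tributylstannyl)methyl]prop-2-en-1-yl}oxy)silane | C=C(C[Sn](CCCC)(CCCC)CCCC)CO[Si](C)(C)C(C)(C)C | intermediate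
14 | (4S,6E,8R)-10-{[(tert-butyldimethylsilyl)oxy]methyl}-8-hydroxy-4-methyl-5-methylideneundeca-6,10-dien-1-yl acetate | C=C(CO[Si](C)(C)C(C)(C)C)C[C@@H](O)/C=C/C(=C)[C@@H](C)CCCOC(C)=O | intermediate
15 | (4S)-5-[(2R,3R)-3-{(1R)-1-hydroxy-3-[(tert-butyldimethylsilyloxy)methyl]but-3-en-1-yl}oxiran-2-yl]-4-methylhex-5-en-1-yl acetate | C=C(CO[Si](C)(C)C(C)(C)C)C[C@@H](O)[C@H]1O[C@@H]1C(=C)[C@@H](C)CCCOC(C)=O | intermediate
16 | 2-(diethoxyphosphoryl)acetic acid | OC(=O)CP(=O)(OCC)OCC | starting material
17 | (1R)-1-{(2R,3R)-3-[(3S)-6-acetoxy-3-methylhex-1-en-2-yl]oxiran-2-yl}-3-{[(tert-butyldimethylsilyl)oxy]methyl}but-3-en-1-yl 2-(diethoxyphosphoryl)acetate | C=C(CO[Si](C)(C)C(C)(C)C)C[C@@H](OC(=O)CP(=O)(OCC)OCC)[C@H]1O[C@@H]1C(=C)[C@@H](C)CCCOC(C)=O | intermediate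
18 | α-(diethoxyphosphoryl) lactone: as 19 but with CH–P(O)(OEt)2 at C11 in place of C=CH2, C11 unassigned (not isolated) | C=C(CO[Si](C)(C)C(C)(C)C)C[C@H]1OC(=O)C(P(=O)(OCC)OCC)[C@@H]1[C@H](O)C(=C)[C@@H](C)CCCOC(C)=O | intermediate
19 | (4S,6S)-6-[(2R,3R)-2-(2-{[(tert-butyldimethylsilyl)oxy]methyl}prop-2-en-1-yl)-4-methylidene-5-oxooxolan-3-yl]-6-hydroxy-4-methyl-5-methylidenehexyl acetate | C=C(CO[Si](C)(C)C(C)(C)C)C[C@H]1OC(=O)C(=C)[C@@H]1[C@H](O)C(=C)[C@@H](C)CCCOC(C)=O | intermediate
20 | (4S)-4-[(3aR,4S,7aR)-6-{[(tert-butyldimethylsilyl)oxy]methyl}-4-hydroxy-3-methylidene-2-oxo-2,3,3a,4,7,7a-hexahydro-1-benzofuran-5-yl]pentyl acetate | CC(C)(C)[Si](C)(C)OCC1=C([C@@H](C)CCCOC(C)=O)[C@@H](O)[C@H]2C(=C)C(=O)O[C@@H]2C1 | intermediate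
21 | (4S)-4-[(3aR,4S,7aR)-4-hydroxy-6-(hydroxymethyl)-3-methylidene-2-oxo-2,3,3a,4,7,7a-hexahydro-1-benzofuran-5-yl]pentyl acetate | OCC1=C([C@@H](C)CCCOC(C)=O)[C@@H](O)[C@H]2C(=C)C(=O)O[C@@H]2C1 | intermediate
22 | methacrylic anhydride | C=C(C)C(=O)OC(=O)C(C)=C | starting material
23 | [(3aR,4S,7aR)-5-[(2S)-5-acetoxypentan-2-yl]-4-hydroxy-3-methylidene-2-oxo-2,3,3a,4,7,7a-hexahydro-1-benzofuran-6-yl]methyl 2-methylprop-2-enoate | C=C(C)C(=O)OCC1=C([C@@H](C)CCCOC(C)=O)[C@@H](O)[C@H]2C(=C)C(=O)O[C@@H]2C1 | target

**Step count and risks**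

Total step count: 14. Longest linear sequence: 12 steps (steps 1–5 and 8–14, from (S)-citronellal).

Steps most likely to fail:

Step 11 (proposed new method). The carbanion may attack the allylic epoxide carbon C6 instead of C7 (6-endo closure), phosphorus may migrate from C11 to the C6 oxygen and lead on towards a cyclopropane, or the epoxide may simply not open below the temperature at which the vinyl epoxide decomposes. The fallback keeps the C11–C7 ring closure but uses a malonate, the classical carbon nucleophile for epoxides, and adds the methylene afterwards. It sets out from epoxy alcohol 15. Steglich esterification with allyl hydrogen malonate (DCC, DMAP, CH2Cl2) would give the mixed allyl malonate ester of 15 F1. NaH in THF (malonic ester alkylation by the epoxide, 5-exo, with inversion at C7) would give the α-(allyloxycarbonyl) lactone F2. Pd(PPh3)4 and morpholine would remove the allyl ester to give the α-carboxy lactone F3. Decarboxylative Mannich methylenation (aqueous CH2O, Et2NH, then NaOAc/AcOH, 70 °C) would give 19, where the route is rejoined.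

Step 12. Ring closure to the tetrasubstituted alkene may stall through unproductive turnover at the doubly branched 1,1-disubstituted C5 alkene, or ruthenium hydrides may isomerise the methylene lactone or the allylic alcohol. The fallback makes the C5=C10 bond by aldol condensation instead of metathesis and sets out from dienal 9. Addition of but-3-enylmagnesium bromide (THF, −78 °C) would give the butenyl dienyl carbinol F4 as a mixture of C8 epimers. Sharpless kinetic resolution under the conditions of step 9 would epoxidise only the (8R)-epimer to the erythro epoxy alcohol F5. Esterification with 16 as in step 10 would give the phosphonoacetate F6. NaH in THF as in the first stage of step 11, with aqueous quench instead of formaldehyde, would give the α-phosphono lactone F7. Ozonolysis (O3, CH2Cl2, −78 °C; Me2S) would cleave the vinyl group and the 1,1-disubstituted alkene together to give the C5-keto C14-aldehyde F8. Pyrrolidinium acetate in CH2Cl2 would bring about intramolecular aldol condensation (aldehyde enamine at C10 onto the C5 ketone) to the cyclohexenecarbaldehyde F9. Luche reduction (NaBH4, CeCl3·7H2O, MeOH, −40 °C) would give the C14 alcohol F10. Horner–Wadsworth–Emmons methylenation (KOtBu, THF, 0 °C; (CH2O)n) would give diol 21, where the route is rejoined.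

Step 8. The catalytic allylation may show poor facial selectivity or slow turnover with this functionalised 2-substituted stannane and a dienal. The fallback sets C8 by resolution instead of asymmetric addition and sets out from alcohol 11 and dienal 9. Appel bromination of 11 (CBr4, PPh3, CH2Cl2, 0 °C) would give the allylic bromide F11. Barbier allylation of 9 with F11 (indium powder, THF/H2O, rt) would give 14 together with its (8S)-epimer F12. The mixture would be taken into step 9, where the D-(−)-tartrate catalyst epoxidises 14 much faster than F12 (Sharpless kinetic resolution), so the route is rejoined at 15 and unreacted F12 is separated by chromatography.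

**Further compounds**

F1 | step 11 | mixed malonate of 15: allyl (1R)-1-{(2R,3R)-3-[(3S)-6-acetoxy-3-methylhex-1-en-2-yl]oxiran-2-yl}-3-{[(tert-butyldimethylsilyl)oxy]methyl}but-3-en-1-yl propanedioate | C=C(CO[Si](C)(C)C(C)(C)C)C[C@@H](OC(=O)CC(=O)OCC=C)[C@H]1O[C@@H]1C(=C)[C@@H](C)CCCOC(C)=O
F2 | step 11 | α-(allyloxycarbonyl) lactone: as 19 but with CH–CO2CH2CH=CH2 at C11 in place of C=CH2 | C=C(CO[Si](C)(C)C(C)(C)C)C[C@H]1OC(=O)C(C(=O)OCC=C)[C@@H]1[C@H](O)C(=C)[C@@H](C)CCCOC(C)=O
F3 | step 11 | α-carboxy lactone: as 19 but with CH–CO2H at C11 in place of C=CH2 | C=C(CO[Si](C)(C)C(C)(C)C)C[C@H]1OC(=O)C(C(=O)O)[C@@H]1[C@H](O)C(=C)[C@@H](C)CCCOC(C)=O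
F4 | step 12 | (4S,6E)-8-hydroxy-4-methyl-5-methylidenedodeca-6,11-dien-1-yl acetate (both C8 epimers) | C=CCCC(O)/C=C/C(=C)[C@@H](C)CCCOC(C)=O
F5 | step 12 | (4S)-5-{(2R,3R)-3-[(1R)-1-hydroxypent-4-en-1-yl]oxiran-2-yl}-4-methylhex-5-en-1-yl acetate | C=CCC[C@@H](O)[C@H]1O[C@@H]1C(=C)[C@@H](C)CCCOC(C)=O
F6 | step 12 | (1R)-1-{(2R,3R)-3-[(3S)-6-acetoxy-3-methylhex-1-en-2-yl]oxiran-2-yl}pent-4-en-1-yl 2-(diethoxyphosphoryl)acetate | C=CCC[C@@H](OC(=O)CP(=O)(OCC)OCC)[C@H]1O[C@@H]1C(=C)[C@@H](C)CCCOC(C)=O
F7 | step 12 | α-phosphono lactone: (4S,6S)-6-[(2R,3R)-2-(but-3-en-1-yl)-4-(diethoxyphosphoryl)-5-oxooxolan-3-yl]-6-hydroxy-4-methyl-5-methylidenehexyl acetate | C=CCC[C@H]1OC(=O)C(P(=O)(OCC)OCC)[C@@H]1[C@H](O)C(=C)[C@@H](C)CCCOC(C)=O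
F8 | step 12 | keto aldehyde: (4S,6S)-6-[(2R,3R)-4-(diethoxyphosphoryl)-5-oxo-2-(3-oxopropyl)oxolan-3-yl]-6-hydroxy-4-methyl-5-oxohexyl acetate | O=CCC[C@H]1OC(=O)C(P(=O)(OCC)OCC)[C@@H]1[C@H](O)C(=O)[C@@H](C)CCCOC(C)=O
F9 | step 12 | (4S)-4-[(3aR,4S,7aR)-3-(diethoxyphosphoryl)-6-formyl-4-hydroxy-2-oxo-2,3,3a,4,7,7a-hexahydro-1-benzofuran-5-yl]pentyl acetate | O=CC1=C([C@@H](C)CCCOC(C)=O)[C@@H](O)[C@H]2C(P(=O)(OCC)OCC)C(=O)O[C@@H]2C1
F10 | step 12 | (4S)-4-[(3aR,4S,7aR)-3-(diethoxyphosphoryl)-4-hydroxy-6-(hydroxymethyl)-2-oxo-2,3,3a,4,7,7a-hexahydro-1-benzofuran-5-yl]pentyl acetate | OCC1=C([C@@H](C)CCCOC(C)=O)[C@@H](O)[C@H]2C(P(=O)(OCC)OCC)C(=O)O[C@@H]2C1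
F11 | step 8 | {[2-(bromomethyl)prop-2-en-1-yl]oxy}(tert-butyl)dimethylsilane | C=C(CBr)CO[Si](C)(C)C(C)(C)C
F12 | step 8 | (4S,6E,8S)-10-{[(tert-butyldimethylsilyl)oxy]methyl}-8-hydroxy-4-methyl-5-methylideneundeca-6,10-dien-1-yl acetate | C=C(CO[Si](C)(C)C(C)(C)C)C[C@H](O)/C=C/C(=C)[C@@H](C)CCCOC(C)=O
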